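**Retrosynthetic overview**
1. Feature used: in ring A (1,2-dioxane, O1–O2–C3–C4–C5–C6) the fully substituted C4 holds the lactone oxygen and stands γ to the C1 carbonyl (C1–C2–C3–C4). Ring B (γ-lactone, O–C1–C2–C3–C4) is therefore cut at C4–O back to the tertiary C4–H of a monocyclic 3-(carboxymethyl)-4-methyl-1,2-dioxane.
2. Ring B is closed last, on the aryl acetate, by manganese/H2O2 carboxylate-directed γ-C–H lactonisation with retention at C4. Acetate methanolysis then frees the phenol.
3. The C6 chain is cut at C2'=C3' (cross-metathesis, diimide) and at C6–C1' (axial Hosomi–Sakurai allylation of a 6-methoxy-1,2-dioxane through its peroxycarbenium ion, which sets C6).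
4. Ring A is formed first, by O2–C3 oxa-Michael closure (C3 set from C4) of a hydroperoxy ketal made by ozonolysis in methanol of a 1,1-disubstituted alkene.
5. The acyclic dienoate comes from the (R)-Roche ester (source of C4) by iodination, Negishi coupling with 2-bromopropene, reduction and HWE olefination. Ring order: A, then B.

Key step: step 12

Assumption: atom labels follow the peroxylactone numbering (C1 carbonyl, C2 its CH2, C3 peroxy CH, C4 methyl-bearing carbon, C5 ring CH2, C6 quaternary peroxy carbon, O1 on C6, O2 on C3, chain C1'–C9' from C6); 4-iodophenyl acetate is taken as purchasable and the preparation of the manganese catalyst is not counted.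

**Step 1**
Reactants: 1 methyl (R)-3-hydroxy-2-methylpropanoate
Product: 2 methyl (S)-3-iodo-2-methylpropanoate
Conditions: I2, PPh3, imidazole, CH2Cl2, 0 °C to rt
Reagents that add atoms: iodine, [I][I]
Why: Appel-type iodination activates the primary OH as an oxyphosphonium ion that iodide displaces by SN2 at CH2, so the neighbouring stereocentre (the future C4) is untouched and the descriptor becomes S only because CH2I outranks CO2Me.

**Step 2**
Reactants: 2 methyl (S)-3-iodo-2-methylpropanoate; 3 2-bromopropene
Product: 5 methyl (R)-2,4-dimethylpent-4-enoate, via zinc reagent 4 (not isolated)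
Conditions: Zn dust (Me3SiCl/BrCH2CH2Br-activated), THF, 35 °C; then 3 (1.5 equiv), PdCl2(dppf) (3 mol %), rt to 40 °C
Reagents that add atoms: zinc, [Zn] (held only in intermediate 4)
Why: Zinc inserts into the primary C–I bond to give an ester-chelated β-zincio ester whose stereocentre is not the metallated carbon, and Negishi coupling with the vinyl bromide on a wide-bite-angle diphosphine palladium catalyst, which holds back β-hydride elimination, forms C5–C6 without any base that could epimerise C4.

**Step 3**
Reactants: 5 methyl (R)-2,4-dimethylpent-4-enoate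
Product: 6 (R)-2,4-dimethylpent-4-enal
Conditions: i-Bu2AlH (1.05 equiv), CH2Cl2, −78 °C; MeOH quench, aq potassium sodium tartrate
Reagents that add atoms: none
Why: In this partial ester reduction the aluminium hemiacetal formed by one hydride is stable at −78 °C and releases the aldehyde only on quench, the isolated alkene is inert, and the non-basic medium keeps the α-stereocentre.

**Step 4**
Reactants: 6 (R)-2,4-dimethylpent-4-enal (crude solution); 7 trimethyl phosphonoacetate
Product: 8 methyl (2E,4R)-4,6-dimethylhepta-2,6-dienoate
Conditions: LiCl, i-Pr2NEt, MeCN, 0 °C to rt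
Reagents that add atoms: none
Why: Horner–Wadsworth–Emmons olefination under the mild LiCl/amine (Masamune–Roush) conditions should give the E-enoate and is soft enough not to epimerise the α-branched aldehyde.

**Step 5**
Reactants: 8 methyl (2E,4R)-4,6-dimethylhepta-2,6-dienoate
Product: 10 methyl (2E,4R)-6-hydroperoxy-6-methoxy-4-methylhept-2-enoate (both C6 epimers), via carbonyl oxide 9 (not isolated)
Conditions: O3/O2, CH2Cl2–MeOH 1:1, NaHCO3, Sudan Red 7B end-point, −78 °C; N2 purge, no reductive work-up
Reagents that add atoms: ozone, [O-][O+]=O; methanol, CO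
Why: In this Criegee ozonolysis in a participating solvent the electron-rich 1,1-disubstituted alkene reacts far faster than the enoate, the primary ozonide splits toward the more substituted carbonyl oxide plus formaldehyde, and methanol traps 9 as the α-methoxy hydroperoxide, whose unselectively formed C6 centre is erased again in step 7.

**Step 6**
Reactants: 10 methyl (2E,4R)-6-hydroperoxy-6-methoxy-4-methylhept-2-enoate
Product: 11 methyl 2-[(3S,4R)-6-methoxy-4,6-dimethyl-1,2-dioxan-3-yl]acetate (C6 anomers, axial OMe expected to dominate)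
Conditions: Et2NH (0.5 equiv), CF3CH2OH, rt
Reagents that add atoms: none
Why: Amine-catalysed intramolecular oxa-Michael addition (6-exo-trig) of the hydroperoxide to the enoate closes ring A at O2–C3, with C3 set by C4 through a chair transition state that keeps C4–CH3 and the acceptor equatorial and C4–H in the alkene plane (allylic 1,3-strain), while reversibility of the addition should drive the mixture to the same 3,4-trans diequatorial isomer.

**Step 7**
Reactants: 11 methyl 2-[(3S,4R)-6-methoxy-4,6-dimethyl-1,2-dioxan-3-yl]acetate; 12 allyltrimethylsilane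
Product: 14 methyl 2-[(3S,4R,6R)-4,6-dimethyl-6-(prop-2-en-1-yl)-1,2-dioxan-3-yl]acetate, via peroxycarbenium ion 13 (not isolated)
Conditions: 12 (3 equiv), TiCl4 (1.1 equiv), CH2Cl2, −78 °C; aq NaHCO3
Reagents that add atoms: none
Why: In this Hosomi–Sakurai allylation of a cyclic peroxyketal TiCl4 ionises either anomer to the same ion 13, whose half-chair keeps the C3 arm and C4–CH3 pseudoequatorial, and the silane attacks C6 along the axial, chair-forming trajectory on the face of the axial C4–H, which places allyl trans to C4–CH3 and cis to the C3 arm (6R).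

**Step 8**
Reactants: 14 methyl 2-[(3S,4R,6R)-4,6-dimethyl-6-(prop-2-en-1-yl)-1,2-dioxan-3-yl]acetate
Product: 15 2-[(3S,4R,6R)-4,6-dimethyl-6-(prop-2-en-1-yl)-1,2-dioxan-3-yl]acetic acid
Conditions: LiOH (3 equiv), THF–H2O 3:1, 0 °C; then 1 M HCl to pH 3
Reagents that add atoms: lithium hydroxide, [Li+].[OH-]
Why: Saponification at 0 °C, where hydroxide attack at the ester carbonyl outruns deprotonation at C2 or C3 (E1cB loss of the peroxide, Kornblum–DeLaMare cleavage), is placed before the arene arrives because hydroxide would strip an aryl acetate first.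

**Step 9**
Reactants: 16 8-bromooct-1-ene; 17 4-iodophenyl acetate
Product: 19 4-(oct-7-en-1-yl)phenyl acetate, via alkylzinc bromide 18 (not isolated)
Conditions: Zn dust, LiCl, THF, 50 °C; then 17, Pd(OAc)2 (1 mol %), SPhos (2 mol %), THF, rt
Reagents that add atoms: zinc, [Zn] (held only in intermediate 18)
Why: LiCl-assisted zinc insertion followed by Negishi sp3–sp2 coupling works here because the alkylzinc halide tolerates the aryl acetate that a Grignard reagent would attack, and the bulky biarylphosphine makes reductive elimination faster than β-hydride elimination and chain walking.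

**Step 10**
Reactants: 15 2-[(3S,4R,6R)-4,6-dimethyl-6-(prop-2-en-1-yl)-1,2-dioxan-3-yl]acetic acid; 19 4-(oct-7-en-1-yl)phenyl acetate
Product: 20 2-[(3S,4R,6R)-6-[(2E)-9-(4-acetoxyphenyl)non-2-en-1-yl]-4,6-dimethyl-1,2-dioxan-3-yl]acetic acid (E drawn, Z isomer also usable)
Conditions: 19 (3 equiv), second-generation Hoveyda–Grubbs catalyst RuCl2(H2IMes)(=CH-C6H4-2-O-i-Pr) (5 mol %), CH2Cl2, 40 °C
Reagents that add atoms: none
Why: Olefin cross-metathesis of two unhindered terminal alkenes is driven by loss of ethene and by an excess of the cheap partner 19, ruthenium alkylidenes tolerate dialkyl peroxides, free acids and aryl esters, and the alkene geometry is irrelevant because the double bond is saturated next.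

**Step 11**
Reactants: 20 2-[(3S,4R,6R)-6-[(2E)-9-(4-acetoxyphenyl)non-2-en-1-yl]-4,6-dimethyl-1,2-dioxan-3-yl]acetic acid
Product: 21 2-[(3S,4R,6R)-6-[9-(4-acetoxyphenyl)nonyl]-4,6-dimethyl-1,2-dioxan-3-yl]acetic acid
Conditions: KO2CN=NCO2K (excess, in portions), AcOH, CH2Cl2, 0 °C to rt
Reagents that add atoms: none
Why: In the diimide reduction the concerted syn transfer of two hydrogens from HN=NH saturates the unpolarised C=C but leaves O–O, arene, ester and acid alone, which catalytic hydrogenation would not.

**Step 12**
Reactants: 21 2-[(3S,4R,6R)-6-[9-(4-acetoxyphenyl)nonyl]-4,6-dimethyl-1,2-dioxan-3-yl]acetic acid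
Product: 22 plakortolide F aryl acetate, the (3S,4S,6R) cis-fused 1,2-dioxane/γ-lactone with C4–CH3, C6–CH3 and the C6 9-(4-acetoxyphenyl)nonyl chain
Conditions: Mn(OTf)2(TIPSpdp) (2 mol %, enantiomer as required to match 21; TIPSpdp = N,N'-bis[(5-triisopropylsilylpyridin-2-yl)methyl]-2,2'-bipyrrolidine), 50% aq H2O2 (1.5 equiv, syringe pump), (CF3)2CHOH–CH2Cl2 4:1, 0 °C
Reagents that add atoms: none
Why: Proposed new method: the carboxylic acid of 21 binds manganese and assists heterolysis of the bound hydroperoxide to a pentavalent manganese oxo carboxylate, whose oxo ligand takes the axial C4–H by 1,7-hydrogen atom transfer across C1–C2–C3–C4 and whose carboxylate oxygen then captures the caged tertiary C4 radical. The closest known reaction type is the retentive carboxylate-directed γ-C–H lactonisation of tertiary and secondary C–H bonds with Mn or Fe aminopyridine catalysts and H2O2, and a trioxane endoperoxide is known to survive the undirected hydroxylation variant, so the new element is a C–H bond β to a dialkyl peroxide oxygen inside a 1,2-dioxane. Ring B (O–C1–C2–C3–C4) closes as a five-membered ring by C4–O bond formation between the tethered carboxylate oxygen and the C4 radical (rebound in the cage), and hydroxyl rebound followed by spontaneous lactonisation of the cis γ-hydroxy acid would lead to the same compound. The new quaternary stereocentre C4 (S) is fixed by retention, because the hydrogen that is replaced lies on the same face of ring A as the equatorial C3 arm and the arm can reach only that face, so only the cis fusion can form. Site selectivity over C3–H (β, α-peroxy), C5–H2 (δ), the chain methylenes and the benzylic CH2 rests on intramolecular delivery from the bound carboxylate, on C4–H being the only γ C–H and tertiary, on the hydrogen-bond-donor solvent that deactivates C–H bonds next to oxygen, and on the acetate that makes the arene and its benzylic position poorer donors. Chemoselectivity for C–H over O–O rests on the choice of manganese, whose divalent state is a far weaker one-electron reductant of dialkyl peroxides than divalent iron, on low catalyst loading with slow H2O2 addition in the cold, and on rebound being much faster than the 3-exo attack of the C4 radical on O2 that would give an epoxide and an alkoxyl radical.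

**Step 13**
Reactants: 22 plakortolide F aryl acetate
Product: 23 plakortolide F
Conditions: K2CO3 (0.2 equiv), MeOH, 0 °C; aq NH4Cl
Reagents that add atoms: none
Why: In this base-catalysed transesterification the aryl acetate is by far the most electrophilic ester (phenoxide leaving group), so catalytic carbonate in cold methanol should free the phenol before the hindered tertiary-alkyl lactone reacts, and any retro-oxa-Michael opening at C3 is reversible and recloses to the cis-fused system.

**Compound list**
1 | methyl (R)-3-hydroxy-2-methylpropanoate (Roche ester) | COC(=O)[C@H](C)CO | starting material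
2 | methyl (S)-3-iodo-2-methylpropanoate | COC(=O)[C@H](C)CI | intermediate
3 | 2-bromopropene | CC(Br)=C | starting material
4 | [(2S)-3-methoxy-2-methyl-3-oxopropyl]zinc iodide | COC(=O)[C@H](C)C[Zn]I | intermediate
5 | methyl (R)-2,4-dimethylpent-4-enoate | COC(=O)[C@H](C)CC(C)=C | intermediate
6 | (R)-2,4-dimethylpent-4-enal | O=C[C@H](C)CC(C)=C | intermediate
7 | trimethyl phosphonoacetate | COC(=O)CP(=O)(OC)OC | starting material
8 | methyl (2E,4R)-4,6-dimethylhepta-2,6-dienoate | COC(=O)/C=C/[C@H](C)CC(C)=C | intermediate
9 | C6 carbonyl oxide of methyl (2E,4R)-4-methyl-6-oxohept-2-enoate | COC(=O)/C=C/[C@H](C)CC(C)=[O+][O-] | intermediate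
10 | methyl (2E,4R)-6-hydroperoxy-6-methoxy-4-methylhept-2-enoate (C6 epimers) | COC(=O)/C=C/[C@H](C)CC(C)(OC)OO | intermediate
11 | methyl 2-[(3S,4R)-6-methoxy-4,6-dimethyl-1,2-dioxan-3-yl]acetate (C6 anomers) | COC1(C)C[C@@H](C)[C@H](CC(=O)OC)OO1 | intermediate
12 | allyltrimethylsilane | C=CC[Si](C)(C)C | starting material
13 | (3S,4R)-3-(2-methoxy-2-oxoethyl)-4,6-dimethyl-1,2-dioxan-6-ylium (peroxycarbenium ion, O1=C6) | CC1=[O+]O[C@@H](CC(=O)OC)[C@H](C)C1 | intermediate
14 | methyl 2-[(3S,4R,6R)-4,6-dimethyl-6-(prop-2-en-1-yl)-1,2-dioxan-3-yl]acetate | C[C@@]1(CC=C)C[C@@H](C)[C@H](CC(=O)OC)OO1 | intermediate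
15 | 2-[(3S,4R,6R)-4,6-dimethyl-6-(prop-2-en-1-yl)-1,2-dioxan-3-yl]acetic acid | C[C@@]1(CC=C)C[C@@H](C)[C@H](CC(=O)O)OO1 | intermediate
16 | 8-bromooct-1-ene | C=CCCCCCCBr | starting material
17 | 4-iodophenyl acetate | CC(=O)Oc1ccc(I)cc1 | starting material
18 | oct-7-en-1-ylzinc bromide | C=CCCCCCC[Zn]Br | intermediate
19 | 4-(oct-7-en-1-yl)phenyl acetate | C=CCCCCCCc1ccc(OC(C)=O)cc1 | intermediate
20 | 2-[(3S,4R,6R)-6-[(2E)-9-(4-acetoxyphenyl)non-2-en-1-yl]-4,6-dimethyl-1,2-dioxan-3-yl]acetic acid | C[C@@]1(C/C=C/CCCCCCc2ccc(OC(C)=O)cc2)C[C@@H](C)[C@H](CC(=O)O)OO1 | intermediate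
21 | 2-[(3S,4R,6R)-6-[9-(4-acetoxyphenyl)nonyl]-4,6-dimethyl-1,2-dioxan-3-yl]acetic acid | C[C@@]1(CCCCCCCCCc2ccc(OC(C)=O)cc2)C[C@@H](C)[C@H](CC(=O)O)OO1 | intermediate
22 | plakortolide F aryl acetate (3S,4S,6R) | C[C@@]1(CCCCCCCCCc2ccc(OC(C)=O)cc2)C[C@]2(C)OC(=O)C[C@@H]2OO1 | intermediate
23 | plakortolide F (3S,4S,6R) | C[C@@]1(CCCCCCCCCc2ccc(O)cc2)C[C@]2(C)OC(=O)C[C@@H]2OO1 | target

**Step count**
Total steps: 13. Longest linear sequence: 12 (steps 1–8 and 10–13, from 1). Step 9 is the one-step side branch.

**Steps most likely to fail**

**Step 12.** Hydrogen abstraction at C4 may be too slow.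
- The C4–H bond is axial and is flanked by the axial C6 chain. It is also inductively deactivated by O2 on C3 and by the carboxyl group.
- Several processes could then take over. The benzylic CH2, the chain methylenes or the arene may be oxidised. The resting divalent manganese may reduce O–O by one electron. The C4 radical may collapse onto O2.
- A poor fit between the chiral ligand and the substrate could slow the reaction further.

The fallback uses known chemistry. The C4–O bond is taken from the chiral pool, and ring A is closed by the known oxa-Michael addition of a hydroperoxide to a butenolide. It sets out from 3 and comes back at 22. Mg in THF turns 3 into isopropenylmagnesium bromide F1. Under CuI catalysis F1 opens commercial (R)-2-methylglycidol (C[C@@]1(CO)CO1) at its CH2 terminus to give (S)-2,4-dimethylpent-4-ene-1,2-diol F2. Parikh–Doering oxidation (SO3·pyridine, DMSO, Et3N) gives (S)-2-hydroxy-2,4-dimethylpent-4-enal F3. Ph3P=C=C=O in hot toluene acylates the tertiary OH, and the intramolecular Wittig reaction that follows gives (S)-5-methyl-5-(2-methylprop-2-en-1-yl)furan-2(5H)-one F4. The conditions of step 5 cleave only the 1,1-disubstituted alkene and give (S)-5-(2-hydroperoxy-2-methoxypropyl)-5-methylfuran-2(5H)-one F5. The conditions of step 6 add the hydroperoxide to the butenolide β-carbon, necessarily cis to the tether, and give the (3S,4S)-6-methoxy peroxylactone F6. The conditions of step 7 give the (3S,4S,6R)-6-allyl peroxylactone F7. Cross-metathesis with 19 as in step 10 gives the (3S,4S,6R)-6-[(2E)-9-(4-acetoxyphenyl)non-2-en-1-yl] peroxylactone F8, and diimide as in step 11 gives 22.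

**Step 7.** Three things may go wrong.
- TiCl4 may bind the peroxide oxygens instead of OMe and trigger heterolytic O–O cleavage with a 1,2-shift.
- Chelation by the ester may hold the ion in another conformer.
- Attack on a fully substituted peroxycarbenium carbon may show poor facial selectivity.

In the fallback the C6–C1' bond is made on a ketone before any peroxide exists, O–O is brought in by SN1 perhydrolysis, and stereocontrol is replaced by separation. It sets out from 8 and comes back at 14. Ozonolysis of 8 in CH2Cl2 with Me2S work-up gives methyl (2E,4R)-4-methyl-6-oxohept-2-enoate F9. Barbier allylation (allyl bromide, indium powder, THF–H2O) adds to the ketone only and gives methyl (2E,4R)-6-hydroxy-4,6-dimethylnona-2,8-dienoate F10 as both C6 epimers. Treatment with 50% H2O2 and catalytic H2SO4 at 0 °C exchanges the tertiary OH for OOH through the tertiary cation and gives methyl (2E,4R)-6-hydroperoxy-4,6-dimethylnona-2,8-dienoate F11. Et2NH in CF3CH2OH, as in step 6, closes both epimers. Chromatography then separates 14 from methyl 2-[(3S,4R,6S)-4,6-dimethyl-6-(prop-2-en-1-yl)-1,2-dioxan-3-yl]acetate F12.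

**Step 6.** Facial selectivity at C3 may be poor if the chair preference of the E-enoate is weak and equilibration is slow. Prolonged exposure to the amine invites base-induced peroxide cleavage.

In the fallback the stereocontrol element becomes enforced allylic 1,3-strain in a Z-acceptor. It sets out from 6 and comes back at 11. Still–Gennari olefination of 6 [(CF3CH2O)2P(O)CH2CO2Me, KN(SiMe3)2, 18-crown-6, THF, −78 °C] gives methyl (2Z,4R)-4,6-dimethylhepta-2,6-dienoate F13. The conditions of step 5 give methyl (2Z,4R)-6-hydroperoxy-6-methoxy-4-methylhept-2-enoate F14. In F14 the ester is cis to C4, so C4–H is forced into the alkene plane and C4–CH3 anti to the incoming O2. Kinetic closure with Et2NH in CF3CH2OH should then give the 3,4-trans dioxane 11 after a short contact time.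

**Further compounds**
F1 | step 12 | isopropenylmagnesium bromide | C=C(C)[Mg]Br
F2 | step 12 | (S)-2,4-dimethylpent-4-ene-1,2-diol | C=C(C)C[C@](CO)(C)O
F3 | step 12 | (S)-2-hydroxy-2,4-dimethylpent-4-enal | C=C(C)C[C@](C=O)(C)O
F4 | step 12 | (S)-5-methyl-5-(2-methylprop-2-en-1-yl)furan-2(5H)-one | C=C(C)C[C@]1(C)OC(=O)C=C1
F5 | step 12 | (S)-5-(2-hydroperoxy-2-methoxypropyl)-5-methylfuran-2(5H)-one (ketal epimers) | COC(C)(OO)C[C@]1(C)OC(=O)C=C1
F6 | step 12 | (3S,4S)-6-methoxy-4,6-dimethyl cis-fused peroxylactone (C6 anomers) | COC1(C)C[C@]2(C)OC(=O)C[C@@H]2OO1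
F7 | step 12 | (3S,4S,6R)-6-allyl-4,6-dimethyl cis-fused peroxylactone | C[C@@]1(CC=C)C[C@]2(C)OC(=O)C[C@@H]2OO1
F8 | step 12 | (3S,4S,6R)-6-[(2E)-9-(4-acetoxyphenyl)non-2-en-1-yl]-4,6-dimethyl cis-fused peroxylactone | C[C@@]1(C/C=C/CCCCCCc2ccc(OC(C)=O)cc2)C[C@]2(C)OC(=O)C[C@@H]2OO1
F9 | step 7 | methyl (2E,4R)-4-methyl-6-oxohept-2-enoate | COC(=O)/C=C/[C@H](C)CC(C)=O
F10 | step 7 | methyl (2E,4R)-6-hydroxy-4,6-dimethylnona-2,8-dienoate (C6 epimers) | COC(=O)/C=C/[C@H](C)CC(C)(O)CC=C
F11 | step 7 | methyl (2E,4R)-6-hydroperoxy-4,6-dimethylnona-2,8-dienoate (C6 epimers) | COC(=O)/C=C/[C@H](C)CC(C)(OO)CC=C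
F12 | step 7 | methyl 2-[(3S,4R,6S)-4,6-dimethyl-6-(prop-2-en-1-yl)-1,2-dioxan-3-yl]acetate | C[C@]1(CC=C)C[C@@H](C)[C@H](CC(=O)OC)OO1
F13 | step 6 | methyl (2Z,4R)-4,6-dimethylhepta-2,6-dienoate | COC(=O)/C=C\[C@H](C)CC(C)=C
F14 | step 6 | methyl (2Z,4R)-6-hydroperoxy-6-methoxy-4-methylhept-2-enoate (C6 epimers) | COC(=O)/C=C\[C@H](C)CC(C)(OC)OO
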